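All runs were generated by integration from invented constants; the scatter is artificial.

- This chemistry is slow: the birch run needs 8.00 h to reach 24% of target, and its readings are still rising at the last one.

| setting | birch | ash | elm | Saturday's | Sunday's | Monday's | Tuesday's |
|---|---|---|---|---|---|---|---|
| starting material | 0.015 M | 0.015 M | 0.015 M | 0.015 M | 0.015 M | 0.015 M | 0.015 M (fed, over 6.40 h) |
| reagent | 1 equiv | 1 equiv | 1 equiv | 1.00 equiv (fed, over 6.40 h) | 1.00 equiv | 1.00 equiv | 1.00 equiv |
| protic impurity | 7.5 mM | 7.5 mM | 7.5 mM | 7.50 mM | 7.50 mM | 7.50 mM | 7.50 mM |
| initiator | 1 mol% | 0.5 mol% | 2 mol% | 1 mol% | 1 mol% | 1 mol% | 1 mol% |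
| remark | run made earlier | run made earlier | run made earlier | a stirred flask in which reagent is dosed at a steady rate over 6.40 h without added volume, worked up at 8.0 h | a closed flask charged with all of it at once and left for 8.0 h | one stirred flow tank at steady state, fed with the mixture as stated, mean residence time 8.0 h | a stirred flask in which starting material is dosed at a steady rate over 6.40 h without added volume, worked up at 8.0 h |
| time |  |  |  | 8.0 h | 8.0 h |  | 8.0 h |

| run | time / h | target / % |
|---|---|---|
| birch | 0.667 | 2 |
| birch | 1.33 | 9 |
| birch | 3.00 | 14 |
| birch | 8.00 | 24 |
| ash | 2.50 | 6 |
| ash | 5.00 | 12 |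
| ash | 8.00 | 16 |
| ash | 10.0 | 19 |
| elm | 0.833 | 8 |
| elm | 2.00 | 8 |
| elm | 4.00 | 18 |
| elm | 10.0 | 35 |

(standard deviation of a reading: 2 percentage points)

- the stated concentrations are those of everything mixed, before any reaction; amounts are the same in each set-up
- the earlier runs were read with a standard deviation of 2 percentage points
- the feed brings no volume worth counting
- the earlier runs were made in a closed, stirred flask

- the set-up with the highest amount of target at the outlet or at the end, in percent of the starting material put in ("none" if the first two lie within 2 percentage points) (Saturday's / Sunday's / Monday's / Tuesday's / none)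
- amount of target at the outlet or at the end, in percent of the starting material put in, Saturday's
- amount of target at the outlet or at the end, in percent of the starting material put in, Sunday's
- amount of target at the outlet or at the end, in percent of the starting material put in, Monday's
- amount of target at the outlet or at the end, in percent of the starting material put in, Tuesday's

- Read one constant from the closed flask: k′, the apparent second-order constant, is target formed divided by the fraction not yet converted, per hour. The last birch reading gives 0.0395 h⁻¹, a reading that carries its scatter.
- The last readings of ash and elm give 0.0235 h⁻¹ and 0.0538 h⁻¹. A loading ratio of 4.00 therefore multiplies k′ by 2.29, and I take its square root, 2.00, as the working law.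
- Now run Saturday's flask in slow motion. In the first instants it holds starting material, initiator and 7.50 mM of protic impurity, and the reagent is just beginning to arrive.
- At the middle of the feed, 3.20 h, at most 0.00750 M of [reagent] has been added. The feed ends at 6.40 h, which leaves a hold until 8.0 h.
- Every earlier run held the same [protic impurity], so these readings cannot separate what it does.
- Replace the ramp by its mean. The mean contact time θ, the end time minus the midpoint of the feed, is the average time a dosed molecule spends in the flask: 4.80 h. That is 60.0% of the time a closed flask gets.
- The Damköhler number k′θ is then 19.0% as a linear estimate. Allowing for consumption, k′θ over one plus k′θ gives 15.9%, so the correction costs 3 percentage points.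
- My reckoning therefore gives 15.9% for Saturday's and the same for Tuesday's, because both share θ, which is shorter than the closed flask's time.
- Sunday's repeats the birch recipe, so I keep 24%. For Monday's, balancing outflow against k′ times the squared unconverted fraction at residence time 8.0 h gives 20.1%.
- The forecast gave 14%, 24%, 20% and 17% for Saturday's, Sunday's, Monday's and Tuesday's, and chose Sunday's, concluding that “Batch should win.”
- The flasks give 16.1% for Saturday's, 23.6% for Sunday's, 19.5% for Monday's and 19.2% for Tuesday's, so Sunday's leads.

    initiator → 2 initiating radical (k = 3.90 × 10⁻⁵ min⁻¹)
    starting material + initiating radical → chain carrier (k = 19100 M⁻¹ s⁻¹)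
    reagent + chain carrier → target + initiating radical (k = 20200 M⁻¹ s⁻¹)
    2 chain carrier → ended chains A (k = 2.30 × 10⁸ M⁻¹ s⁻¹)
    2 initiating radical → ended chains B (k = 3.00 × 10⁷ M⁻¹ s⁻¹)
    reagent + target → over-reaction product (k = 0.0356 M⁻¹ min⁻¹)
    starting material + protic impurity → quenched substrate (k = 0.629 M⁻¹ min⁻¹)

- Saturday's lands on the reckoned 15.9%, while Tuesday's, at the same θ, stands 3.3 points above it; at 8.00 h Tuesday's holds 0.0166% of ended chains A against 0.0306% in Saturday's. Now take the neighbour flask, Saturday's recipe with 4 mol% of initiator: the square-root law raises k′ to 0.0789 h⁻¹, θ stays 4.80 h, the reckoning gives 27.5%, and that flask gives 28.4%.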